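Target: upper unit 2R,3R,4S (2,3-cis, 3,4-cis), lower unit 2R,3R. Cuts, in order: the galloyl ester C–O, the interflavan C4–C8 bond, the lower C2–aryl bond, and the lower pyran ring at O1–C2 and C3–C4.
Enabling feature: lower C4 is an unsubstituted CH2 on C4a, ortho to the phenolic O1 on C8a, so O1=C8a–C4a=C4H2 is an o-quinone methide, and C3(O)–C2 maps onto a glycolate enolate. Because the methide carbon is not prochiral, all induction can be placed in the enolate.
Forward: the lower pyran ring (ring C of the gallocatechin unit) is the only skeleton ring that is made, by an o-quinone methide/chiral glycolate enolate Michael–lactonisation. Every other ring is bought, and no ring is closed afterwards.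
Then: aryl onto the lactone carbonyl and hydride at C2; bromination at C8; C8-lithium onto 4-oxo-epicatechin and hydride at C4; desilylation, galloylation, hydrogenolysis.
Stereochemistry: lower C3 from the (S)-4-benzyloxazolidinone auxiliary; lower C2 by hydride anti to the axial 3-silyloxy group of the 2-aryl oxocarbenium ion (2,3-cis); upper C2 and C3 from (−)-epicatechin; upper C4 by β-face hydride to the 4-aryl cation (aryl α).
Key step: step 4

Remark: compounds 1, 4, 5, 10, 18 and 28 are taken as purchasable; α and β follow the flavan convention (3-O of epicatechin is α).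

Step 1
Reactants: 1 3,5-bis(benzyloxy)phenol
Product: 2 3,5-bis(benzyloxy)-2-[(dimethylamino)methyl]phenol
Conditions: [Me2N=CH2]I, K2CO3, CH2Cl2, 0 °C → rt
Reagents that add atoms: Eschenmoser's salt (N,N-dimethylmethylideneammonium iodide), C=[N+](C)C.[I-]
Why: Phenolic Mannich reaction, in which the hydrogen-bonded phenol–iminium pair directs the aminomethyl group to an ortho carbon (the two ortho carbons of 1 are equivalent) and so places the future C4 next to the future O1.

Step 2
Reactants: 2 3,5-bis(benzyloxy)-2-[(dimethylamino)methyl]phenol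
Product: 3 {[2,4-bis(benzyloxy)-6-hydroxyphenyl]methyl}trimethylammonium iodide
Conditions: MeI, acetone, 0 °C → rt; salt collected by filtration
Reagents that add atoms: iodomethane, CI
Why: Menshutkin quaternisation, faster at the tertiary benzylic amine than O-methylation of the un-ionised phenol, turns the amine into the leaving group of an o-quinone methide precursor.

Step 3
Reactants: 4 (4S)-4-benzyl-1,3-oxazolidin-2-one; 5 {[tert-butyl(dimethyl)silyl]oxy}acetic acid
Product: 6 (4S)-4-benzyl-3-({[tert-butyl(dimethyl)silyl]oxy}acetyl)-1,3-oxazolidin-2-one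
Conditions: 5, t-BuCOCl, Et3N, THF, −20 °C; then 4, LiCl, rt
Reagents that add atoms: none
Why: N-Acylation of the oxazolidinone through the mixed pivalic anhydride is the standard entry to Evans glycolate imides and touches no stereocentre.

Step 4
Reactants: 3 {[2,4-bis(benzyloxy)-6-hydroxyphenyl]methyl}trimethylammonium iodide; 6 (4S)-4-benzyl-3-({[tert-butyl(dimethyl)silyl]oxy}acetyl)-1,3-oxazolidin-2-one
Product: 9 (3R)-5,7-bis(benzyloxy)-3-{[tert-butyl(dimethyl)silyl]oxy}-3,4-dihydro-2H-chromen-2-one, via o-quinone methide 7 (not isolated), via imide phenolate 8 (not isolated)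
Conditions: 6 (2.2 equiv), NaN(SiMe3)2 (2.2 equiv), THF, −78 °C; 3 in THF/DMPU added slowly, −78 → −40 °C, then 0 °C; AcOH
Reagents that add atoms: none
Why: Proposed new method: one equivalent of the enolate acts as base (and is recovered as 6) to turn 3 into its phenolate, which expels trimethylamine by 1,4-elimination to give o-quinone methide 7 (O1=C8a–C4a=C4H2); the chelated sodium (Z)-enolate of 6 then adds through carbon to the methide carbon (C3–C4 bond), and the phenolate 8 so formed attacks the exocyclic imide carbonyl in a 6-exo-trig acyl substitution that closes the O1–C2 bond and releases the auxiliary, a formal [4+2] annulation. The closest known reaction types are the Evans glycolate alkylation of sodium imide enolates with benzylic and allylic halides, the classical C-alkylation of enolates with phenolic Mannich-base methiodides, and the Lewis-base-catalysed ammonium enolate/o-quinone methide annulations that give 3,4-dihydrocoumarins. The only new stereocentre, C3, is set by the (S)-4-benzyl group of the auxiliary: the methide carbon approaches the enolate face remote from it, which gives 3R. The o-quinone methide itself needs no facial control, because its methide carbon is an unsubstituted CH2 that becomes the C4 methylene. The step needs C- over O-alkylation of the enolate and capture of 7 faster than its self-condensation; the soft carbon terminus of the chelated enolate, its excess and the slow low-temperature release of 7 should secure both, and the cold acidic quench guards the α-silyloxy lactone against epimerisation.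

Step 5
Reactants: 10 5-bromo-1,2,3-trimethoxybenzene
Product: 11 5-bromobenzene-1,2,3-triol
Conditions: BBr3, CH2Cl2, −78 °C → rt; then H2O
Reagents that add atoms: none
Why: Lewis-acid cleavage of the three aryl methyl ethers (BBr3 demethylation) leaves the aryl bromide untouched.

Step 6
Reactants: 11 5-bromobenzene-1,2,3-triol
Product: 12 1,2,3-tris(benzyloxy)-5-bromobenzene
Conditions: BnBr, K2CO3, DMF, rt
Reagents that add atoms: benzyl bromide, BrCc1ccccc1
Why: Williamson etherification of the three phenols gives the benzyl-protected precursor of the trihydroxyphenyl ring.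

Step 7
Reactants: 9 (3R)-5,7-bis(benzyloxy)-3-{[tert-butyl(dimethyl)silyl]oxy}-3,4-dihydro-2H-chromen-2-one; 12 1,2,3-tris(benzyloxy)-5-bromobenzene
Product: 16 (2R,3R)-5,7-bis(benzyloxy)-2-[3,4,5-tris(benzyloxy)phenyl]-3-{[tert-butyl(dimethyl)silyl]oxy}chromane, via aryllithium 13 (not isolated), via lactol 14 (not isolated), via oxocarbenium ion 15 (not isolated)
Conditions: 12, n-BuLi, THF/PhMe, −78 °C; 9, −78 °C; AcOH (1 equiv); then Et3SiH, BF3·OEt2, CH2Cl2, −78 → −20 °C
Reagents that add atoms: none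
Why: Bromine–lithium exchange gives 13, which adds once to the aryl-ester carbonyl of 9 (lactone to lactol, as in C-aryl glycoside synthesis), and BF3·OEt2 ionises lactol 14 or its open hydroxy-ketone tautomer to the same planar 2-aryl oxocarbenium ion 15, in which A(1,2) strain with the coplanar aryl holds the 3-silyloxy group pseudoaxial, so that Et3SiH delivers hydride axially anti to it and C2 becomes R with the aryl cis to O3 (reductive etherification, the hydride-last route to 2,3-cis-flavans).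

Step 8
Reactants: 16 (2R,3R)-5,7-bis(benzyloxy)-2-[3,4,5-tris(benzyloxy)phenyl]-3-{[tert-butyl(dimethyl)silyl]oxy}chromane
Product: 17 (2R,3R)-8-bromo-5,7-bis(benzyloxy)-2-[3,4,5-tris(benzyloxy)phenyl]-3-{[tert-butyl(dimethyl)silyl]oxy}chromane
Conditions: NBS, CH2Cl2, −78 °C → rt
Reagents that add atoms: N-bromosuccinimide, O=C1CCC(=O)N1Br
Why: Electrophilic aromatic bromination goes to C8 of the phloroglucinol-type ring A, which is flanked by the ring oxygen and is more accessible than C6 between two benzyloxy groups, as is the rule for benzylated flavan-3-ols, while the trialkoxyphenyl ring is less activated.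

Step 9
Reactants: 18 (−)-epicatechin
Product: 19 5,7,3′,4′-tetra-O-benzyl-(−)-epicatechin
Conditions: BnBr, K2CO3, DMF, 0 °C → rt
Reagents that add atoms: benzyl bromide, BrCc1ccccc1
Why: Williamson etherification of the four phenols with carbonate as base leaves the secondary alcohol free and avoids the strongly basic conditions that epimerise C2.

Step 10
Reactants: 19 5,7,3′,4′-tetra-O-benzyl-(−)-epicatechin
Product: 20 3,5,7,3′,4′-penta-O-benzyl-(−)-epicatechin
Conditions: NaH, BnBr, DMF, 0 °C → rt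
Reagents that add atoms: benzyl bromide, BrCc1ccccc1
Why: Williamson etherification of the axial 3-hydroxyl gives a 3-O protecting group that withstands the aryllithium and acid steps and falls in the final hydrogenolysis.

Step 11
Reactants: 20 3,5,7,3′,4′-penta-O-benzyl-(−)-epicatechin
Product: 21 4β-hydroxy-3,5,7,3′,4′-penta-O-benzyl-(−)-epicatechin (4-OH trans to the 3-benzyloxy group)
Conditions: DDQ, CH2Cl2/H2O (18:1), rt
Reagents that add atoms: water, O
Why: DDQ abstracts hydride from C4, the position benzylic to the dialkoxy ring A, and water captures the resulting cation trans to the 3-benzyloxy group (benzylic C–H oxidation of protected flavan-3-ols).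

Step 12
Reactants: 21 4β-hydroxy-3,5,7,3′,4′-penta-O-benzyl-(−)-epicatechin
Product: 22 4-oxo-3,5,7,3′,4′-penta-O-benzyl-(−)-epicatechin (2,3-cis chroman-4-one with the C2 and C3 configurations of epicatechin)
Conditions: Dess–Martin periodinane, CH2Cl2, rt
Reagents that add atoms: none
Why: Dess–Martin oxidation of the secondary benzylic alcohol proceeds under near-neutral conditions that should not epimerise C3, now α to the ketone.

Step 13
Reactants: 17 (2R,3R)-8-bromo-5,7-bis(benzyloxy)-2-[3,4,5-tris(benzyloxy)phenyl]-3-{[tert-butyl(dimethyl)silyl]oxy}chromane; 22 4-oxo-3,5,7,3′,4′-penta-O-benzyl-(−)-epicatechin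
Product: 24 silyl-protected benzylated 4-hydroxy 4→8 dimer (tertiary carbinol, lower aryl expected β at C4), via 8-lithioflavan 23 (not isolated)
Conditions: 17, t-BuLi (2.1 equiv), THF, −78 °C; 22, −78 → −40 °C; aq NH4Cl
Reagents that add atoms: none
Why: Bromine–lithium exchange followed by 1,2-addition of aryllithium 23 to the 4-ketone is the aryllithium/4-oxoflavan union used for 4,8-linked flavan dimers, and although the aryl is expected to enter anti to the axial 3-benzyloxy group, the C4 configuration of 24 is of no consequence because step 14 erases it.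

Step 14
Reactants: 24 tertiary carbinol
Product: 26 silyl-protected benzylated 4α→8 dimer (upper C4 aryl cis to the 3-benzyloxy group), via C4 cation 25 (not isolated)
Conditions: Bu3SnH, CF3CO2H, CH2Cl2, 0 °C
Reagents that add atoms: none
Why: Ionic hydrogenation, in which the acid ionises the tertiary doubly benzylic alcohol to the planar cation 25 and Bu3SnH transfers hydride to its β-face, anti to the pseudoaxial 3-benzyloxy group, so that the aryl group is left α (3,4-cis) and both C4 epimers of 24 converge.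

Step 15
Reactants: 26 silyl-protected 4α→8 dimer
Product: 27 benzylated 4α→8 dimer (lower 3-OH free)
Conditions: Bu4NF, AcOH, THF, rt → 50 °C
Reagents that add atoms: none
Why: Fluoride-mediated Si–O cleavage frees the lower 3-hydroxyl as the only unprotected oxygen, the benzyl ethers being inert.

Step 16
Reactants: 27 dimer with free lower 3-OH; 28 3,4,5-tris(benzyloxy)benzoic acid
Product: 29 fully benzylated dimer gallate
Conditions: DCC, DMAP, CH2Cl2, rt
Reagents that add atoms: none
Why: Steglich esterification acylates the single free hydroxyl with retention at C3, as in the galloylation of benzylated epigallocatechin.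

Step 17
Reactants: 29 fully benzylated dimer gallate
Product: 30 target
Conditions: H2 (1 atm), Pd(OH)2/C, THF/MeOH, rt
Reagents that add atoms: none
Why: Hydrogenolysis removes all thirteen benzyl ethers, while the galloyl ester and the flavan C2–O1 and C4–C8 bonds should survive, as they do in the final deprotection of benzylated catechin gallates and procyanidins.

Compound list
1 | 3,5-bis(benzyloxy)phenol | Oc1cc(OCc2ccccc2)cc(OCc2ccccc2)c1 | starting material
2 | 3,5-bis(benzyloxy)-2-[(dimethylamino)methyl]phenol | CN(C)Cc1c(O)cc(OCc2ccccc2)cc1OCc1ccccc1 | intermediate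
3 | {[2,4-bis(benzyloxy)-6-hydroxyphenyl]methyl}trimethylammonium iodide | C[N+](C)(C)Cc1c(O)cc(OCc2ccccc2)cc1OCc1ccccc1.[I-] | intermediate
4 | (4S)-4-benzyl-1,3-oxazolidin-2-one | O=C1N[C@@H](Cc2ccccc2)CO1 | starting material
5 | {[tert-butyl(dimethyl)silyl]oxy}acetic acid | CC(C)(C)[Si](C)(C)OCC(=O)O | starting material
6 | (4S)-4-benzyl-3-({[tert-butyl(dimethyl)silyl]oxy}acetyl)-1,3-oxazolidin-2-one | CC(C)(C)[Si](C)(C)OCC(=O)N1C(=O)OC[C@@H]1Cc1ccccc1 | intermediate
7 | 3,5-bis(benzyloxy)-6-methylidenecyclohexa-2,4-dien-1-one (o-quinone methide) | C=C1C(=O)C=C(OCc2ccccc2)C=C1OCc1ccccc1 | intermediate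
8 | sodium 3,5-bis(benzyloxy)-2-[(2R)-3-[(4S)-4-benzyl-2-oxo-1,3-oxazolidin-3-yl]-2-{[tert-butyl(dimethyl)silyl]oxy}-3-oxopropyl]phenolate | [Na+].[O-]c1cc(OCc2ccccc2)cc(OCc2ccccc2)c1C[C@@H](O[Si](C)(C)C(C)(C)C)C(=O)N1C(=O)OC[C@@H]1Cc1ccccc1 | intermediate
9 | (3R)-5,7-bis(benzyloxy)-3-{[tert-butyl(dimethyl)silyl]oxy}-3,4-dihydro-2H-chromen-2-one | CC(C)(C)[Si](C)(C)O[C@@H]1Cc2c(OCc3ccccc3)cc(OCc3ccccc3)cc2OC1=O | intermediate
10 | 5-bromo-1,2,3-trimethoxybenzene | COc1cc(Br)cc(OC)c1OC | starting material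
11 | 5-bromobenzene-1,2,3-triol | Oc1cc(Br)cc(O)c1O | intermediate
12 | 1,2,3-tris(benzyloxy)-5-bromobenzene | Brc1cc(OCc2ccccc2)c(OCc2ccccc2)c(OCc2ccccc2)c1 | intermediate
13 | [3,4,5-tris(benzyloxy)phenyl]lithium | [Li]c1cc(OCc2ccccc2)c(OCc2ccccc2)c(OCc2ccccc2)c1 | intermediate
14 | (3R)-5,7-bis(benzyloxy)-2-[3,4,5-tris(benzyloxy)phenyl]-3-{[tert-butyl(dimethyl)silyl]oxy}chroman-2-ol (lactol, both C2 epimers, in equilibrium with the open hydroxy ketone) | CC(C)(C)[Si](C)(C)O[C@@H]1Cc2c(OCc3ccccc3)cc(OCc3ccccc3)cc2OC1(O)c1cc(OCc2ccccc2)c(OCc2ccccc2)c(OCc2ccccc2)c1 | intermediate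
15 | (3R)-5,7-bis(benzyloxy)-2-[3,4,5-tris(benzyloxy)phenyl]-3-{[tert-butyl(dimethyl)silyl]oxy}-3,4-dihydrochromen-1-ylium (cyclic oxocarbenium ion) | CC(C)(C)[Si](C)(C)O[C@@H]1Cc2c(OCc3ccccc3)cc(OCc3ccccc3)cc2[O+]=C1c1cc(OCc2ccccc2)c(OCc2ccccc2)c(OCc2ccccc2)c1 | intermediate
16 | (2R,3R)-5,7-bis(benzyloxy)-2-[3,4,5-tris(benzyloxy)phenyl]-3-{[tert-butyl(dimethyl)silyl]oxy}chromane (3-O-silyl penta-O-benzyl-epigallocatechin) | CC(C)(C)[Si](C)(C)O[C@@H]1Cc2c(OCc3ccccc3)cc(OCc3ccccc3)cc2O[C@@H]1c1cc(OCc2ccccc2)c(OCc2ccccc2)c(OCc2ccccc2)c1 | intermediate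
17 | (2R,3R)-8-bromo-5,7-bis(benzyloxy)-2-[3,4,5-tris(benzyloxy)phenyl]-3-{[tert-butyl(dimethyl)silyl]oxy}chromane | CC(C)(C)[Si](C)(C)O[C@@H]1Cc2c(OCc3ccccc3)cc(OCc3ccccc3)c(Br)c2O[C@@H]1c1cc(OCc2ccccc2)c(OCc2ccccc2)c(OCc2ccccc2)c1 | intermediate
18 | (−)-epicatechin, (2R,3R) | O[C@@H]1Cc2c(O)cc(O)cc2O[C@@H]1c1ccc(O)c(O)c1 | starting material
19 | 5,7,3′,4′-tetra-O-benzyl-(−)-epicatechin | O[C@@H]1Cc2c(OCc3ccccc3)cc(OCc3ccccc3)cc2O[C@@H]1c1ccc(OCc2ccccc2)c(OCc2ccccc2)c1 | intermediate
20 | 3,5,7,3′,4′-penta-O-benzyl-(−)-epicatechin | C(c1ccccc1)O[C@@H]1Cc2c(OCc3ccccc3)cc(OCc3ccccc3)cc2O[C@@H]1c1ccc(OCc2ccccc2)c(OCc2ccccc2)c1 | intermediate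
21 | 4β-hydroxy-3,5,7,3′,4′-penta-O-benzyl-(−)-epicatechin (2,3-cis, 3,4-trans) | O[C@H]1c2c(OCc3ccccc3)cc(OCc3ccccc3)cc2O[C@H](c2ccc(OCc3ccccc3)c(OCc3ccccc3)c2)[C@@H]1OCc1ccccc1 | intermediate
22 | 4-oxo-3,5,7,3′,4′-penta-O-benzyl-(−)-epicatechin (2,3-cis) | O=C1c2c(OCc3ccccc3)cc(OCc3ccccc3)cc2O[C@H](c2ccc(OCc3ccccc3)c(OCc3ccccc3)c2)[C@@H]1OCc1ccccc1 | intermediate
23 | {(2R,3R)-5,7-bis(benzyloxy)-2-[3,4,5-tris(benzyloxy)phenyl]-3-{[tert-butyl(dimethyl)silyl]oxy}chroman-8-yl}lithium | CC(C)(C)[Si](C)(C)O[C@@H]1Cc2c(OCc3ccccc3)cc(OCc3ccccc3)c([Li])c2O[C@@H]1c1cc(OCc2ccccc2)c(OCc2ccccc2)c(OCc2ccccc2)c1 | intermediate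
24 | silyl-protected benzylated 4-hydroxy 4→8 dimer (tertiary carbinol, 4-aryl β, 4-OH α) | CC(C)(C)[Si](C)(C)O[C@@H]1Cc2c(OCc3ccccc3)cc(OCc3ccccc3)c([C@@]3(O)c4c(OCc5ccccc5)cc(OCc5ccccc5)cc4O[C@H](c4ccc(OCc5ccccc5)c(OCc5ccccc5)c4)[C@@H]3OCc3ccccc3)c2O[C@@H]1c1cc(OCc2ccccc2)c(OCc2ccccc2)c(OCc2ccccc2)c1 | intermediate
25 | 4-aryl-flavan-4-ylium ion derived from 24 (planar at upper C4) | CC(C)(C)[Si](C)(C)O[C@@H]1Cc2c(OCc3ccccc3)cc(OCc3ccccc3)c([C+]3c4c(OCc5ccccc5)cc(OCc5ccccc5)cc4O[C@H](c4ccc(OCc5ccccc5)c(OCc5ccccc5)c4)[C@@H]3OCc3ccccc3)c2O[C@@H]1c1cc(OCc2ccccc2)c(OCc2ccccc2)c(OCc2ccccc2)c1 | intermediate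
26 | silyl-protected benzylated 4α→8 dimer | CC(C)(C)[Si](C)(C)O[C@@H]1Cc2c(OCc3ccccc3)cc(OCc3ccccc3)c([C@@H]3c4c(OCc5ccccc5)cc(OCc5ccccc5)cc4O[C@H](c4ccc(OCc5ccccc5)c(OCc5ccccc5)c4)[C@@H]3OCc3ccccc3)c2O[C@@H]1c1cc(OCc2ccccc2)c(OCc2ccccc2)c(OCc2ccccc2)c1 | intermediate
27 | benzylated 4α→8 dimer | O[C@@H]1Cc2c(OCc3ccccc3)cc(OCc3ccccc3)c([C@@H]3c4c(OCc5ccccc5)cc(OCc5ccccc5)cc4O[C@H](c4ccc(OCc5ccccc5)c(OCc5ccccc5)c4)[C@@H]3OCc3ccccc3)c2O[C@@H]1c1cc(OCc2ccccc2)c(OCc2ccccc2)c(OCc2ccccc2)c1 | intermediate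
28 | 3,4,5-tris(benzyloxy)benzoic acid | OC(=O)c1cc(OCc2ccccc2)c(OCc2ccccc2)c(OCc2ccccc2)c1 | starting material
29 | fully benzylated dimer gallate | O=C(O[C@@H]1Cc2c(OCc3ccccc3)cc(OCc3ccccc3)c([C@@H]3c4c(OCc5ccccc5)cc(OCc5ccccc5)cc4O[C@H](c4ccc(OCc5ccccc5)c(OCc5ccccc5)c4)[C@@H]3OCc3ccccc3)c2O[C@@H]1c1cc(OCc2ccccc2)c(OCc2ccccc2)c(OCc2ccccc2)c1)c1cc(OCc2ccccc2)c(OCc2ccccc2)c(OCc2ccccc2)c1 | intermediate
30 | target | O=C(O[C@@H]1Cc2c(O)cc(O)c([C@@H]3c4c(O)cc(O)cc4O[C@H](c4ccc(O)c(O)c4)[C@@H]3O)c2O[C@@H]1c1cc(O)c(O)c(O)c1)c1cc(O)c(O)c(O)c1 | target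

Total step count: 17. Longest linear sequence: 10 steps (1, 2, 4, 7, 8, 13, 14, 15, 16, 17).

Steps most likely to fail

Step 4. The o-quinone methide may self-condense before the enolate captures it, the enolate may react through oxygen, and the α-silyloxy lactone may epimerise under the basic conditions of the lactonisation. The fallback sets out from 1 and uses known reaction types. Condensation of 1 with paraformaldehyde and Meldrum's acid (pyridine, MeCN, heat; ortho C-alkylation, then lactonisation with loss of acetone and carbon dioxide) should give 5,7-bis(benzyloxy)-3,4-dihydro-2H-chromen-2-one F1. Its sodium enolate (NaN(SiMe3)2, THF, −78 °C) is hydroxylated with the antipode of (camphorsulfonyl)oxaziridine that delivers the 3R alcohol (Davis enolate oxidation), to give (3R)-5,7-bis(benzyloxy)-3-hydroxy-3,4-dihydro-2H-chromen-2-one F2. Silylation (t-BuMe2SiCl, imidazole, DMF) rejoins the route at 9.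

Step 7. The aryllithium may add twice after collapse of the tetrahedral adduct to the ketone, or may enolise the lactone and erode C3, and the oxocarbenium ion may lose the C3 proton before hydride transfer. The fallback sets out from 9. Aminolysis with MeNH(OMe)·HCl and AlMe3 (CH2Cl2, 0 °C) opens the lactone to the Weinreb amide (2R)-3-[2,4-bis(benzyloxy)-6-hydroxyphenyl]-2-{[tert-butyl(dimethyl)silyl]oxy}-N-methoxy-N-methylpropanamide F3. Two equivalents of 13 (the first deprotonates the phenol) then stop cleanly at the aryl ketone, which is the open tautomer of lactol 14. The route is rejoined at 14 and continues with Et3SiH and BF3·OEt2 as in step 7.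

Step 1. Aminomethylation of the triply activated ring may also occur para to the hydroxyl or twice. The fallback sets out from 1. Magnesium-mediated ortho-formylation (MgCl2, Et3N, paraformaldehyde, MeCN, reflux; Casnati–Skattebøl reaction, ortho-specific through the magnesium phenoxide) should give 4,6-bis(benzyloxy)-2-hydroxybenzaldehyde F4. Reductive amination (Me2NH, NaBH(OAc)3, 1,2-dichloroethane) rejoins the route at 2.

Further compounds
F1 | step 4 | 5,7-bis(benzyloxy)-3,4-dihydro-2H-chromen-2-one | O=C1CCc2c(OCc3ccccc3)cc(OCc3ccccc3)cc2O1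
F2 | step 4 | (3R)-5,7-bis(benzyloxy)-3-hydroxy-3,4-dihydro-2H-chromen-2-one | O[C@@H]1Cc2c(OCc3ccccc3)cc(OCc3ccccc3)cc2OC1=O
F3 | step 7 | (2R)-3-[2,4-bis(benzyloxy)-6-hydroxyphenyl]-2-{[tert-butyl(dimethyl)silyl]oxy}-N-methoxy-N-methylpropanamide | CON(C)C(=O)[C@@H](Cc1c(O)cc(OCc2ccccc2)cc1OCc1ccccc1)O[Si](C)(C)C(C)(C)C
F4 | step 1 | 4,6-bis(benzyloxy)-2-hydroxybenzaldehyde | O=Cc1c(O)cc(OCc2ccccc2)cc1OCc1ccccc1
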